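**Plan**

1. Retrosynthetic cuts, in order: the three benzyl–O bonds; the lactone C3–CH2Ar bond (enolate alkylation); the benzofuran C5–CH2 bond (aryl Grignard opening of a cyclopropane-fused lactone); then, together, O1–C7a and C2–C3 of the dihydrobenzofuran (aldol/O-arylation annulation of an ortho-iodoarylacetate with O-benzylvanillin); last the ArCH2–CO2R homologation.
2. Forward order: anisole ring A (as a 2-iodo-5-bromoarylacetate) → dihydrofuran ring B closed onto ring A while guaiacyl ring C is attached (step 4) → lactone ring D, made beforehand from (R)-epichlorohydrin and dimethyl malonate, joined at C5 → guaiacyl ring E by alkylation → debenzylation.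
3. Enabling feature: C3 of ring B bears the CH2OH carbon, which at the ester level makes C3–H acidic, and C2 is a doubly benzylic carbinol carbon, so C2–C3 is a reversible aldol bond; C7a lies ortho to C3a on ring A, so the aldolate oxygen O1 sits in five-ring distance of a ring carbon that can carry iodine.
4. Stereochemistry: C2 of ring B from a chiral diamine on copper acting on interconverting aldolates (dynamic kinetic), C3 by base epimerisation to trans; lactone C4 from (R)-epichlorohydrin; lactone C3 by alkylation anti to the C4 substituent.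

Key step: step 4

Assumption: the sense of induction of the chiral diamine in step 4 cannot be predicted from precedent; the (1R,2R) ligand is written and its antipode would be used if the first experiment shows the opposite sense.

**Route**

Step 1
Reactants: 1 2-amino-5-bromo-3-methoxybenzoic acid
Product: 3 5-bromo-2-iodo-3-methoxybenzoic acid, via arenediazonium hydrogensulfate 2 (not isolated)
Conditions: NaNO2, aq. H2SO4, MeCN, 0 °C; then KI, H2O, 0 → 50 °C
Reagents that add atoms: potassium iodide, [K+].[I-]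
Why: Diazotisation and displacement of N2 by iodide (Sandmeyer-type iodination, the standard route from anthranilic acids to 2-iodobenzoic acids) should place iodine on the carbon that becomes C7a.

Step 2
Reactants: 3 5-bromo-2-iodo-3-methoxybenzoic acid
Product: 5 1-(5-bromo-2-iodo-3-methoxyphenyl)-2-diazoethan-1-one, via acid chloride 4 (not isolated)
Conditions: (COCl)2, cat. DMF, CH2Cl2, 0 → 23 °C; then Me3SiCHN2, THF/MeCN, 0 °C
Reagents that add atoms: (trimethylsilyl)diazomethane, C[Si](C)(C)C=[N+]=[N-]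
Why: Acylation of the diazoalkane by the acid chloride, with chloride removing the silyl group, should give the α-diazoketone (first stage of the Arndt–Eistert homologation).

Step 3
Reactants: 5 1-(5-bromo-2-iodo-3-methoxyphenyl)-2-diazoethan-1-one
Product: 7 tert-butyl 2-(5-bromo-2-iodo-3-methoxyphenyl)acetate, via arylketene 6 (not isolated)
Conditions: PhCO2Ag (10 mol%), Et3N, t-BuOH/THF, 50 °C, dark
Reagents that add atoms: tert-butanol, CC(C)(C)O
Why: Silver-promoted Wolff rearrangement should give the arylketene, which tert-butanol traps as the homologated ester (second stage of the Arndt–Eistert homologation).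

Step 4
Reactants: 7 tert-butyl 2-(5-bromo-2-iodo-3-methoxyphenyl)acetate; 8 4-(benzyloxy)-3-methoxybenzaldehyde
Product: 10 tert-butyl (2S,3S)-2-[4-(benzyloxy)-3-methoxyphenyl]-5-bromo-7-methoxy-2,3-dihydro-1-benzofuran-3-carboxylate, via caesium aldolate 9 (not isolated)
Conditions: CuI (10 mol%), (1R,2R)-N,N'-dimethyl-1,2-diphenylethane-1,2-diamine (20 mol%), Cs2CO3 (2.5 equiv), 8 (1.5 equiv), 4 Å MS, DMF, 25 °C
Reagents that add atoms: none
Why: Proposed new method: Cs2CO3 reversibly deprotonates the arylacetate CH2 of 7 (more acidic than the alcohols such couplings normally engage), the enolate adds to 8 to form C2–C3, and the diamine-ligated monovalent copper alkoxide derived from 9 then adds oxidatively to the adjacent C–I bond and reductively eliminates O1–C7a, so both bonds arise in one flask. The closest known reaction types are the CuI/chiral 1,2-diamine enantioselective intramolecular aryl C–O coupling that turns 2-(2-halobenzyl)propane-1,3-diols into chiral 2,3-dihydrobenzofurans and base-mediated aldol/ring-closure cascades of 2-haloarylacetic esters; their merger under dynamic kinetic control has not been shown. Ring B closes in a five-membered exo mode, the alkoxide oxygen attacking the iodine-bearing sp2 carbon ortho to the side chain (Ullmann-type etherification through a six-membered cupracycle). C2 is controlled by the ligand, because the doubly benzylic C2–C3 bond of the aldolates should break and re-form (retro-aldol) faster than ring closure, so that all material drains through the faster diastereomeric copper transition state, taken to be that of the (S)-alkoxide (Curtin–Hammett); C3 is controlled thermodynamically, the ester α-proton letting any cis ester epimerise under carbonate to the trans (2S,3S) isomer. The step needs C–I over C–Br and O- over C-arylation selectivity, secured by the ortho position of iodine (only it allows five-ring closure at 25 °C, the remote bromide has no internal partner, and the iodide, flanked by OMe and the side chain, is too hindered for intermolecular coupling). It also needs ring closure to outrun dehydration of the aldol, which the tert-butyl ester (no Claisen self-condensation, no lactonisation) and the mild carbonate base should favour.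

Step 5
Reactants: 10 tert-butyl (2S,3S)-2-[4-(benzyloxy)-3-methoxyphenyl]-5-bromo-7-methoxy-2,3-dihydro-1-benzofuran-3-carboxylate
Product: 11 [(2S,3R)-2-[4-(benzyloxy)-3-methoxyphenyl]-5-bromo-7-methoxy-2,3-dihydro-1-benzofuran-3-yl]methanol
Conditions: i-Bu2AlH (3 equiv), CH2Cl2, −78 → 0 °C; Rochelle salt work-up
Reagents that add atoms: none
Why: Hydride reduction of the ester to the primary alcohol at low temperature should leave the aryl bromide and the C3 configuration untouched (the descriptor changes from S to R only through the priority rules).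

Step 6
Reactants: 11 [(2S,3R)-2-[4-(benzyloxy)-3-methoxyphenyl]-5-bromo-7-methoxy-2,3-dihydro-1-benzofuran-3-yl]methanol
Product: 12 (2S,3R)-2-[4-(benzyloxy)-3-methoxyphenyl]-3-[(benzyloxy)methyl]-5-bromo-7-methoxy-2,3-dihydro-1-benzofuran
Conditions: NaH, BnBr, cat. Bu4NI, THF/DMF, 0 → 23 °C
Reagents that add atoms: benzyl bromide, BrCc1ccccc1
Why: Williamson etherification should mask the only acidic proton before the organomagnesium step, with a group that leaves in the final hydrogenolysis.

Step 7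
Reactants: 13 (R)-epichlorohydrin; 14 dimethyl malonate
Product: 15 methyl (1S,5R)-2-oxo-3-oxabicyclo[3.1.0]hexane-1-carboxylate
Conditions: NaOMe (1.05 equiv), MeOH, 0 → 65 °C
Reagents that add atoms: none
Why: Malonate opening of the epoxide at CH2, re-closure to the transposed epoxide, 3-exo-tet cyclopropanation with inversion at the stereogenic carbon and lactonisation (the known epichlorohydrin/malonate cyclopropane-lactone synthesis) should give the (1S,5R) bicycle from the (R)-epoxide.

Step 8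
Reactants: 12 (2S,3R)-2-[4-(benzyloxy)-3-methoxyphenyl]-3-[(benzyloxy)methyl]-5-bromo-7-methoxy-2,3-dihydro-1-benzofuran; 15 methyl (1S,5R)-2-oxo-3-oxabicyclo[3.1.0]hexane-1-carboxylate
Product: 18 methyl (3S,4R)-4-{[(2S,3R)-2-[4-(benzyloxy)-3-methoxyphenyl]-3-[(benzyloxy)methyl]-7-methoxy-2,3-dihydro-1-benzofuran-5-yl]methyl}-2-oxooxolane-3-carboxylate, via aryl Grignard reagent 16 (not isolated), via magnesium enolate 17 (not isolated)
Conditions: Mg, LiCl, THF, 40 °C; then CuI (15 mol%), 15 (1.3 equiv), THF, −30 → 0 °C; aq. NH4Cl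
Reagents that add atoms: none
Why: Copper-catalysed homoconjugate (SN2-type) addition of the aryl Grignard reagent to the CH2 of the doubly activated cyclopropane should form the C5–CH2 bond and leave the ring-fusion carbon untouched as lactone C4 (R); C3 of the product is epimerisable and of no consequence.

Step 9
Reactants: 18 methyl (3S,4R)-4-{[(2S,3R)-2-[4-(benzyloxy)-3-methoxyphenyl]-3-[(benzyloxy)methyl]-7-methoxy-2,3-dihydro-1-benzofuran-5-yl]methyl}-2-oxooxolane-3-carboxylate
Product: 19 (4R)-4-{[(2S,3R)-2-[4-(benzyloxy)-3-methoxyphenyl]-3-[(benzyloxy)methyl]-7-methoxy-2,3-dihydro-1-benzofuran-5-yl]methyl}oxolan-2-one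
Conditions: LiCl, H2O, DMSO, 140 °C
Reagents that add atoms: none
Why: Krapcho dealkoxycarbonylation (chloride demethylation, loss of CO2, protonation) should remove the activating ester without touching C4.

Step 10
Reactants: 20 [4-(benzyloxy)-3-methoxyphenyl]methanol
Product: 21 1-(benzyloxy)-4-(bromomethyl)-2-methoxybenzene
Conditions: PBr3, Et2O, 0 °C
Reagents that add atoms: phosphorus tribromide, BrP(Br)Br
Why: Conversion of the benzylic alcohol into the bromide through its phosphite ester should give the alkylating agent, to be used freshly prepared.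

Step 11
Reactants: 19 (4R)-4-{[(2S,3R)-2-[4-(benzyloxy)-3-methoxyphenyl]-3-[(benzyloxy)methyl]-7-methoxy-2,3-dihydro-1-benzofuran-5-yl]methyl}oxolan-2-one; 21 1-(benzyloxy)-4-(bromomethyl)-2-methoxybenzene
Product: 23 (3R,4R)-3-{[4-(benzyloxy)-3-methoxyphenyl]methyl}-4-{[(2S,3R)-2-[4-(benzyloxy)-3-methoxyphenyl]-3-[(benzyloxy)methyl]-7-methoxy-2,3-dihydro-1-benzofuran-5-yl]methyl}oxolan-2-one, via lithium enolate 22 (not isolated)
Conditions: LiN(SiMe3)2, THF, −78 °C; then 21, −78 → −40 °C
Reagents that add atoms: none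
Why: Lactone enolate alkylation should occur on the face anti to the C4 substituent and so give the trans (3R,4R) dibenzylbutyrolactone, the classical stereocontrol of lignan lactone synthesis.

Step 12
Reactants: 23 (3R,4R)-3-{[4-(benzyloxy)-3-methoxyphenyl]methyl}-4-{[(2S,3R)-2-[4-(benzyloxy)-3-methoxyphenyl]-3-[(benzyloxy)methyl]-7-methoxy-2,3-dihydro-1-benzofuran-5-yl]methyl}oxolan-2-one
Product: 24 lappaol A, (3R,4R)-3-[(4-hydroxy-3-methoxyphenyl)methyl]-4-{[(2S,3R)-2-(4-hydroxy-3-methoxyphenyl)-3-(hydroxymethyl)-7-methoxy-2,3-dihydro-1-benzofuran-5-yl]methyl}oxolan-2-one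
Conditions: H2 (1 atm), 10% Pd/C, EtOAc/MeOH, 23 °C
Reagents that add atoms: none
Why: Catalytic hydrogenolysis should cleave the two aryl benzyl ethers and the primary benzyl ether, which react faster than the cyclic benzylic aryl ether of ring B, and no stereocentre is involved.

**Compound list**

1 | 2-amino-5-bromo-3-methoxybenzoic acid | COc1cc(Br)cc(C(=O)O)c1N | starting material
2 | 4-bromo-2-carboxy-6-methoxybenzenediazonium hydrogensulfate | COc1cc(Br)cc(C(=O)O)c1[N+]#N.OS(=O)(=O)[O-] | intermediate (not isolated)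
3 | 5-bromo-2-iodo-3-methoxybenzoic acid | COc1cc(Br)cc(C(=O)O)c1I | intermediate
4 | 5-bromo-2-iodo-3-methoxybenzoyl chloride | COc1cc(Br)cc(C(=O)Cl)c1I | intermediate (not isolated)
5 | 1-(5-bromo-2-iodo-3-methoxyphenyl)-2-diazoethan-1-one | COc1cc(Br)cc(C(=O)C=[N+]=[N-])c1I | intermediate
6 | 2-(5-bromo-2-iodo-3-methoxyphenyl)ethen-1-one (arylketene) | COc1cc(Br)cc(C=C=O)c1I | intermediate (not isolated)
7 | tert-butyl 2-(5-bromo-2-iodo-3-methoxyphenyl)acetate | COc1cc(Br)cc(CC(=O)OC(C)(C)C)c1I | intermediate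
8 | 4-(benzyloxy)-3-methoxybenzaldehyde | COc1cc(C=O)ccc1OCc1ccccc1 | starting material
9 | caesium (1S,2S)-1-[4-(benzyloxy)-3-methoxyphenyl]-2-(5-bromo-2-iodo-3-methoxyphenyl)-3-tert-butoxy-3-oxopropan-1-olate (productive member of the interconverting aldolate mixture) | Brc1cc(OC)c(I)c(c1)[C@H](C(=O)OC(C)(C)C)[C@@H](c1ccc(OCc3ccccc3)c(OC)c1)[O-].[Cs+] | intermediate (not isolated)
10 | tert-butyl (2S,3S)-2-[4-(benzyloxy)-3-methoxyphenyl]-5-bromo-7-methoxy-2,3-dihydro-1-benzofuran-3-carboxylate | Brc1cc(OC)c2c(c1)[C@H](C(=O)OC(C)(C)C)[C@@H](c1ccc(OCc3ccccc3)c(OC)c1)O2 | intermediate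
11 | [(2S,3R)-2-[4-(benzyloxy)-3-methoxyphenyl]-5-bromo-7-methoxy-2,3-dihydro-1-benzofuran-3-yl]methanol | Brc1cc(OC)c2c(c1)[C@H](CO)[C@@H](c1ccc(OCc3ccccc3)c(OC)c1)O2 | intermediate
12 | (2S,3R)-2-[4-(benzyloxy)-3-methoxyphenyl]-3-[(benzyloxy)methyl]-5-bromo-7-methoxy-2,3-dihydro-1-benzofuran | Brc1cc(OC)c2c(c1)[C@H](COCc1ccccc1)[C@@H](c1ccc(OCc3ccccc3)c(OC)c1)O2 | intermediate
13 | (R)-epichlorohydrin, (2R)-2-(chloromethyl)oxirane | ClC[C@H]1CO1 | starting material
14 | dimethyl malonate | COC(=O)CC(=O)OC | starting material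
15 | methyl (1S,5R)-2-oxo-3-oxabicyclo[3.1.0]hexane-1-carboxylate | COC(=O)[C@@]12C(=O)OC[C@@H]1C2 | intermediate
16 | {(2S,3R)-2-[4-(benzyloxy)-3-methoxyphenyl]-3-[(benzyloxy)methyl]-7-methoxy-2,3-dihydro-1-benzofuran-5-yl}magnesium bromide | Br[Mg]c1cc(OC)c2c(c1)[C@H](COCc1ccccc1)[C@@H](c1ccc(OCc3ccccc3)c(OC)c1)O2 | intermediate (not isolated)
17 | bromomagnesium enolate of methyl (4R)-4-{[(2S,3R)-2-[4-(benzyloxy)-3-methoxyphenyl]-3-[(benzyloxy)methyl]-7-methoxy-2,3-dihydro-1-benzofuran-5-yl]methyl}-2-oxooxolane-3-carboxylate | COC(=O)C1=C(O[Mg]Br)OC[C@@H]1Cc1cc(OC)c2c(c1)[C@H](COCc1ccccc1)[C@@H](c1ccc(OCc3ccccc3)c(OC)c1)O2 | intermediate (not isolated)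
18 | methyl (3S,4R)-4-{[(2S,3R)-2-[4-(benzyloxy)-3-methoxyphenyl]-3-[(benzyloxy)methyl]-7-methoxy-2,3-dihydro-1-benzofuran-5-yl]methyl}-2-oxooxolane-3-carboxylate (trans isomer drawn; C3 epimerisable) | COC(=O)[C@H]1C(=O)OC[C@@H]1Cc1cc(OC)c2c(c1)[C@H](COCc1ccccc1)[C@@H](c1ccc(OCc3ccccc3)c(OC)c1)O2 | intermediate
19 | (4R)-4-{[(2S,3R)-2-[4-(benzyloxy)-3-methoxyphenyl]-3-[(benzyloxy)methyl]-7-methoxy-2,3-dihydro-1-benzofuran-5-yl]methyl}oxolan-2-one | O=C1C[C@@H](Cc2cc(OC)c3c(c2)[C@H](COCc2ccccc2)[C@@H](c2ccc(OCc4ccccc4)c(OC)c2)O3)CO1 | intermediate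
20 | [4-(benzyloxy)-3-methoxyphenyl]methanol | COc1cc(CO)ccc1OCc1ccccc1 | starting material
21 | 1-(benzyloxy)-4-(bromomethyl)-2-methoxybenzene | COc1cc(CBr)ccc1OCc1ccccc1 | intermediate
22 | lithium enolate of lactone 19, lithium (3R)-3-{[(2S,3R)-2-[4-(benzyloxy)-3-methoxyphenyl]-3-[(benzyloxy)methyl]-7-methoxy-2,3-dihydro-1-benzofuran-5-yl]methyl}-2,3-dihydrofuran-5-olate | [Li]OC1=C[C@@H](Cc2cc(OC)c3c(c2)[C@H](COCc2ccccc2)[C@@H](c2ccc(OCc4ccccc4)c(OC)c2)O3)CO1 | intermediate (not isolated)
23 | (3R,4R)-3-{[4-(benzyloxy)-3-methoxyphenyl]methyl}-4-{[(2S,3R)-2-[4-(benzyloxy)-3-methoxyphenyl]-3-[(benzyloxy)methyl]-7-methoxy-2,3-dihydro-1-benzofuran-5-yl]methyl}oxolan-2-one | COc1cc(C[C@H]2C(=O)OC[C@@H]2Cc2cc(OC)c3c(c2)[C@H](COCc2ccccc2)[C@@H](c2ccc(OCc4ccccc4)c(OC)c2)O3)ccc1OCc1ccccc1 | intermediate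
24 | lappaol A, (3R,4R)-3-[(4-hydroxy-3-methoxyphenyl)methyl]-4-{[(2S,3R)-2-(4-hydroxy-3-methoxyphenyl)-3-(hydroxymethyl)-7-methoxy-2,3-dihydro-1-benzofuran-5-yl]methyl}oxolan-2-one | COc1cc(C[C@H]2C(=O)OC[C@@H]2Cc2cc(OC)c3c(c2)[C@H](CO)[C@@H](c2ccc(O)c(OC)c2)O3)ccc1O | target

**Count**

Total steps: 12. Longest linear sequence: 10 (steps 1–6, 8, 9, 11, 12).

**Steps most likely to fail, with fallbacks**

Step 4 (proposed new method). What may go wrong: insufficient discrimination between the interconverting aldolates in the ring closure, or retro-aldol exchange too slow to feed the faster-closing alkoxide; dehydration of the aldol to the 2,3-diarylacrylate; O-arylation of the ester enolate oxygen; base-induced β-elimination that reopens ring B. The fallback makes the two bonds one after the other by known chemistry and sets out from diazoketone 5. Wolff rearrangement in aqueous dioxane (PhCO2Ag, Et3N) should give 2-(5-bromo-2-iodo-3-methoxyphenyl)acetic acid F1. Mixed-anhydride acylation (t-BuCOCl, Et3N, then (4S)-4-benzyl-1,3-oxazolidin-2-one and LiCl) should give (4S)-4-benzyl-3-[2-(5-bromo-2-iodo-3-methoxyphenyl)acetyl]-1,3-oxazolidin-2-one F2. Evans syn-aldol addition to 8 (n-Bu2BOTf, i-Pr2NEt, CH2Cl2, −78 → 0 °C) should set both centres and give (4S)-4-benzyl-3-[(2S,3S)-3-[4-(benzyloxy)-3-methoxyphenyl]-2-(5-bromo-2-iodo-3-methoxyphenyl)-3-hydroxypropanoyl]-1,3-oxazolidin-2-one F3. LiBH4 should remove the auxiliary to give (1S,2R)-1-[4-(benzyloxy)-3-methoxyphenyl]-2-(5-bromo-2-iodo-3-methoxyphenyl)propane-1,3-diol F4, and TBSCl/imidazole should silylate the primary hydroxyl to give (1S,2R)-1-[4-(benzyloxy)-3-methoxyphenyl]-2-(5-bromo-2-iodo-3-methoxyphenyl)-3-[(tert-butyldimethylsilyl)oxy]propan-1-ol F5. Ullmann ring closure (CuI, 1,10-phenanthroline, Cs2CO3, toluene, 80 °C), now with no retro-aldol pathway, should give tert-butyl{[(2S,3R)-2-[4-(benzyloxy)-3-methoxyphenyl]-5-bromo-7-methoxy-2,3-dihydro-1-benzofuran-3-yl]methoxy}dimethylsilane F6. Bu4NF should then give alcohol 11, where the route is rejoined.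

Step 8. What may go wrong: slow or incomplete magnesium insertion into the electron-rich bromide on small scale, homocoupling of the aryl, or 1,2-addition of the Grignard reagent to the lactone or ester carbonyl instead of cyclopropane opening. The fallback builds the lactone on the arene instead and sets out from bromide 12. Bromine–lithium exchange (n-BuLi, THF, −78 °C) and DMF should give (2S,3R)-2-[4-(benzyloxy)-3-methoxyphenyl]-3-[(benzyloxy)methyl]-7-methoxy-2,3-dihydro-1-benzofuran-5-carbaldehyde F7. Stobbe condensation with dimethyl succinate (KOt-Bu, t-BuOH) should give (3E)-4-{(2S,3R)-2-[4-(benzyloxy)-3-methoxyphenyl]-3-[(benzyloxy)methyl]-7-methoxy-2,3-dihydro-1-benzofuran-5-yl}-3-(methoxycarbonyl)but-3-enoic acid F8. Asymmetric hydrogenation (H2, [Rh(cod)(Me-DuPhos)]BF4, MeOH, the ligand antipode that delivers the 3R acid) should give (3R)-4-{(2S,3R)-2-[4-(benzyloxy)-3-methoxyphenyl]-3-[(benzyloxy)methyl]-7-methoxy-2,3-dihydro-1-benzofuran-5-yl}-3-(methoxycarbonyl)butanoic acid F9. Reduction of the ester in the potassium carboxylate (KOH; CaCl2/NaBH4, EtOH) and acidification should close the lactone and give 19, where the route is rejoined.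

Step 12. What may go wrong: over-reduction by hydrogenolysis of the benzylic C2–O1 bond of ring B, or incomplete cleavage of the primary benzyl ether. The fallback replaces reduction by Lewis-acid dealkylation with a cation scavenger: from 23, BCl3 and pentamethylbenzene (CH2Cl2, −78 °C) should remove all three benzyl groups and give 24 directly; no new compound is made.

Further compounds
F1 | step 4 | 2-(5-bromo-2-iodo-3-methoxyphenyl)acetic acid | COc1cc(Br)cc(CC(=O)O)c1I
F2 | step 4 | (4S)-4-benzyl-3-[2-(5-bromo-2-iodo-3-methoxyphenyl)acetyl]-1,3-oxazolidin-2-one | COc1cc(Br)cc(CC(=O)N2[C@@H](Cc3ccccc3)COC2=O)c1I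
F3 | step 4 | (4S)-4-benzyl-3-[(2S,3S)-3-[4-(benzyloxy)-3-methoxyphenyl]-2-(5-bromo-2-iodo-3-methoxyphenyl)-3-hydroxypropanoyl]-1,3-oxazolidin-2-one | Brc1cc(OC)c(I)c(c1)[C@H](C(=O)N1[C@@H](Cc3ccccc3)COC1=O)[C@@H](c1ccc(OCc3ccccc3)c(OC)c1)O
F4 | step 4 | (1S,2R)-1-[4-(benzyloxy)-3-methoxyphenyl]-2-(5-bromo-2-iodo-3-methoxyphenyl)propane-1,3-diol | Brc1cc(OC)c(I)c(c1)[C@H](CO)[C@@H](c1ccc(OCc3ccccc3)c(OC)c1)O
F5 | step 4 | (1S,2R)-1-[4-(benzyloxy)-3-methoxyphenyl]-2-(5-bromo-2-iodo-3-methoxyphenyl)-3-[(tert-butyldimethylsilyl)oxy]propan-1-ol | Brc1cc(OC)c(I)c(c1)[C@H](CO[Si](C)(C)C(C)(C)C)[C@@H](c1ccc(OCc3ccccc3)c(OC)c1)O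
F6 | step 4 | tert-butyl{[(2S,3R)-2-[4-(benzyloxy)-3-methoxyphenyl]-5-bromo-7-methoxy-2,3-dihydro-1-benzofuran-3-yl]methoxy}dimethylsilane | Brc1cc(OC)c2c(c1)[C@H](CO[Si](C)(C)C(C)(C)C)[C@@H](c1ccc(OCc3ccccc3)c(OC)c1)O2
F7 | step 8 | (2S,3R)-2-[4-(benzyloxy)-3-methoxyphenyl]-3-[(benzyloxy)methyl]-7-methoxy-2,3-dihydro-1-benzofuran-5-carbaldehyde | O=Cc1cc(OC)c2c(c1)[C@H](COCc1ccccc1)[C@@H](c1ccc(OCc3ccccc3)c(OC)c1)O2
F8 | step 8 | (3E)-4-{(2S,3R)-2-[4-(benzyloxy)-3-methoxyphenyl]-3-[(benzyloxy)methyl]-7-methoxy-2,3-dihydro-1-benzofuran-5-yl}-3-(methoxycarbonyl)but-3-enoic acid | OC(=O)C/C(C(=O)OC)=C\c1cc(OC)c2c(c1)[C@H](COCc1ccccc1)[C@@H](c1ccc(OCc3ccccc3)c(OC)c1)O2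
F9 | step 8 | (3R)-4-{(2S,3R)-2-[4-(benzyloxy)-3-methoxyphenyl]-3-[(benzyloxy)methyl]-7-methoxy-2,3-dihydro-1-benzofuran-5-yl}-3-(methoxycarbonyl)butanoic acid | OC(=O)C[C@H](C(=O)OC)Cc1cc(OC)c2c(c1)[C@H](COCc1ccccc1)[C@@H](c1ccc(OCc3ccccc3)c(OC)c1)O2
F0 | step 12 | none | none
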